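The synthesis rests on cutting the C4a''–C5'' bond in ring A of unit 2. That ring carries oxygen on C5'', C7'' and C8a'' (O1'') and the C4'' carbonyl on C4a''. This is the acylphloroglucinol pattern of a folded poly-β-carbonyl chain. Rings B and C of unit 2, the C3'–C3'' bond and the whole benzyl-protected unit 1 are therefore assembled first as a 2,3-diaryl-4-pyranone whose C6 carries a CH2–CO–CH2–CO2Me chain. A single Mg(OMe)2-induced Claisen closure from pyranone C5 onto the ester then builds ring A and, through enolisation, both of its free phenols. Hydrogenolysis finishes the synthesis.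

Key step: step 10

Assumption: the target has no stereocentre and the C3'–C3'' axis is taken as freely rotating. The only stereo-element on the route is the E alkene of the chalcone, and it is erased on flavone formation.
Protecting groups: O5, O4' and O4''' are carried as benzyl ethers. These survive I2/DMSO, TsOH, amide base and Mg(OMe)2. Early release of O4' next to the benzyl ketone would invite cyclodehydration to a 2-arylbenzofuran.
Abbreviation: Ar* = 2-benzyloxy-5-(5-benzyloxy-7-methoxy-4-oxo-4H-chromen-2-yl)phenyl, that is ring B of unit 1 carrying protected unit 1 and bonded through C3'.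

Step 1
Reactants: 1 2',6'-dihydroxy-4'-methoxyacetophenone
Product: 2 2'-benzyloxy-6'-hydroxy-4'-methoxyacetophenone
Conditions: BnBr (1.05 equiv), K2CO3 (1.1 equiv), acetone, reflux
Reagents that add atoms: benzyl bromide, BrCc1ccccc1
Why: Williamson ether synthesis that should stop after one alkylation, because the two hydroxyls are equivalent at the start and the remaining one is locked in a hydrogen bond to the ketone, where it is kept as the future O1 of unit 1.

Step 2
Reactants: 3 3-bromo-4-hydroxybenzaldehyde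
Product: 4 4-benzyloxy-3-bromobenzaldehyde
Conditions: BnBr, K2CO3, DMF, 50 °C
Reagents that add atoms: benzyl bromide, BrCc1ccccc1
Why: Williamson ether synthesis on an acidic para-formyl phenol, masking O4' with a group that withstands every later acidic, basic and palladium-catalysed step.

Step 3
Reactants: 2 2'-benzyloxy-6'-hydroxy-4'-methoxyacetophenone; 4 4-benzyloxy-3-bromobenzaldehyde
Product: 5 (E)-1-(2-benzyloxy-6-hydroxy-4-methoxyphenyl)-3-(4-benzyloxy-3-bromophenyl)prop-2-en-1-one
Conditions: KOH (50 % aq), EtOH, rt; then dilute HCl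
Reagents that add atoms: none
Why: Claisen–Schmidt condensation between the only enolisable ketone and a non-enolisable aldehyde, in which E1cB loss of water gives the conjugated E alkene under thermodynamic control.

Step 4
Reactants: 5 (E)-2'-hydroxychalcone
Product: 6 5-benzyloxy-2-(4-benzyloxy-3-bromophenyl)-7-methoxychromen-4-one
Conditions: I2 (10 mol %), DMSO, 120 °C
Reagents that add atoms: none
Why: Iodine-catalysed oxidative cyclisation of a 2'-hydroxychalcone with DMSO as terminal oxidant, a standard flavone synthesis to which the aryl bromide, the methyl ether and the benzyl ethers are inert.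

Step 5
Reactants: 6 3'-bromoflavone; 7 4'-benzyloxyacetophenone
Product: 8 5-benzyloxy-2-{4-benzyloxy-3-[2-(4-benzyloxyphenyl)-2-oxoethyl]phenyl}-7-methoxychromen-4-one (Ar*–CH2–CO–C6H4-4-OBn)
Conditions: 7 (1.3 equiv), Pd2(dba)3 (2 mol %), Xantphos (5 mol %), K3PO4, toluene, 90 °C
Reagents that add atoms: none
Why: Palladium-catalysed α-arylation of a methyl ketone (Buchwald–Hartwig type: oxidative addition of zerovalent palladium into the C3'–Br bond, enolate binding, reductive elimination), with the mild base K3PO4 sparing the flavone and the chelating wide-bite-angle Xantphos favouring mono-arylation and leaving no vacant site for C–H insertion into the neighbouring benzyl ether.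

Step 6
Reactants: 9 but-2-ynoic acid
Product: 10 pentafluorophenyl but-2-ynoate
Conditions: C6F5OH, DCC, CH2Cl2, 0 °C to rt
Reagents that add atoms: pentafluorophenol, Oc1c(F)c(F)c(F)c(F)c1F
Why: Carbodiimide-mediated esterification that should give a storable active ester without exposing the conjugated alkyne to HCl, as acid chloride formation would.

Step 7
Reactants: 8 benzyl ketone Ar*–CH2–CO–C6H4-4-OBn; 10 pentafluorophenyl but-2-ynoate
Product: 12 3-Ar*-2-(4-benzyloxyphenyl)-6-methyl-4H-pyran-4-one, via acetylenic diketone 11 (not isolated)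
Conditions: MgBr2·OEt2 (3 equiv), i-Pr2NEt (4 equiv), CH2Cl2, 0 °C to rt; 1 M HCl wash; then TsOH·H2O (10 mol %), toluene, 60 °C
Reagents that add atoms: none
Why: Soft-enolisation C-acylation of the acidic benzyl ketone with an active ester, steered to carbon by magnesium chelation of the β-diketonate 11, followed by acid-catalysed 6-endo-dig oxa-Michael addition of the aroyl enol oxygen to the ynone, the known passage from acetylenic β-diketones to 4-pyranones.

Step 8
Reactants: 12 6-methylpyranone
Product: 13 [3-Ar*-2-(4-benzyloxyphenyl)-4-oxo-4H-pyran-6-yl]acetic acid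
Conditions: LiN(SiMe3)2 (2.2 equiv), THF, −78 °C; dry CO2, −78 to 0 °C; cold 1 M HCl to pH 3, no heating
Reagents that add atoms: carbon dioxide, O=C=O
Why: Lateral (vinylogous) deprotonation and carboxylation, known for 2-methyl-4-pyranones and 2-methylchromones, in which LiN(SiMe3)2 is basic enough only for the vinylogous methyl ketone position and leaves the vinylic C3–H of the flavone and the benzyl ethers alone, while the second equivalent takes up the more acidic CH2 of the carboxylate formed.

Step 9
Reactants: 13 pyranylacetic acid; 14 potassium methyl malonate (MeO2CCH2CO2K)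
Product: 16 methyl 4-[3-Ar*-2-(4-benzyloxyphenyl)-4-oxo-4H-pyran-6-yl]-3-oxobutanoate, via acyl imidazolide 15 (not isolated)
Conditions: 1,1'-carbonyldiimidazole, THF, rt; then 14, MgCl2, Et3N, MeCN–THF, rt to 40 °C; 1 M HCl
Reagents that add atoms: none
Why: Masamune–Brooks homologation, in which imidazolide 15 is C-acylated by the magnesium chelate of the malonate half-ester with loss of CO2 under nearly neutral conditions that suit an enolisable acid prone to decarboxylation.

Step 10
Reactants: 16 pyranone ketoester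
Product: 18 5,4',4'''-tri-O-benzyl ether of the target with free 5''- and 7''-hydroxyls, via 4aH-trione tautomer 17 (not isolated)
Conditions: Mg(OMe)2 (6 equiv), MeOH–THF, 65 °C; then 1 M HCl
Reagents that add atoms: none
Why: Mg(OMe)2 removes a proton from the C6–CH2 group, which lies between the chain ketone and the pyranone, and the resulting vinylogous enolate spreads its charge through C6=C5 to the C4 oxygen, so that C5 becomes the only carbon nucleophile able to reach the ester (attack from the exocyclic carbon would need a four-membered ring). C5 adds to the ester carbonyl and methoxide leaves, a 6-exo-trig acyl substitution that forms C4a''–C5'' and closes ring A as trione 17, which enolises twice to the aromatic 5'',7''-diol; its magnesium chelate between O5'' and the C4'' carbonyl makes the closure irreversible. The closest known reaction type is the alkoxide- or Mg(OMe)2-induced Claisen (Dieckmann-type) cyclisation of 3,5,7-triketo esters and of pyrone-masked polyketo esters to acylphloroglucinols and 5,7-dihydroxychromones. No stereocentre survives, because C4a'' of 17 is flattened on aromatisation. The step needs Claisen closure in preference to aldol closure or lactonisation, and the intact pyranone secures this: the C8a'' oxygen is tied up as O1'' so no 2-pyranone can form, the C4'' carbonyl is held out of reach of the terminal methylene, and C3'' is blocked by Ar*. Deprotonation also makes the pyranone electron-rich and so less open to methoxide, while the benzyl ethers and the flavone of unit 1 do not react with Mg(OMe)2 in methanol.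

Step 11
Reactants: 18 tri-O-benzyl biflavone
Product: 19 CNP0254254.0, 5-hydroxy-2-{4-hydroxy-3-[5,7-dihydroxy-2-(4-hydroxyphenyl)-4-oxochromen-3-yl]phenyl}-7-methoxychromen-4-one
Conditions: H2 (1 atm), Pd/C (10 wt %), THF–MeOH, rt
Reagents that add atoms: none
Why: Heterogeneous catalytic hydrogenolysis of three aryl benzyl ethers, routinely applied to flavones at one atmosphere without touching the conjugated C2=C3 bonds, the aryl methyl ether or the free phenols.

Compound list
1 | 2',6'-dihydroxy-4'-methoxyacetophenone | CC(=O)c1c(O)cc(OC)cc1O | starting material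
2 | 2'-benzyloxy-6'-hydroxy-4'-methoxyacetophenone | CC(=O)c1c(O)cc(OC)cc1OCc1ccccc1 | intermediate
3 | 3-bromo-4-hydroxybenzaldehyde | O=Cc1ccc(O)c(Br)c1 | starting material
4 | 4-benzyloxy-3-bromobenzaldehyde | O=Cc1ccc(OCc2ccccc2)c(Br)c1 | intermediate
5 | (E)-1-(2-benzyloxy-6-hydroxy-4-methoxyphenyl)-3-(4-benzyloxy-3-bromophenyl)prop-2-en-1-one | COc1cc(O)c(C(=O)/C=C/c2ccc(OCc3ccccc3)c(Br)c2)c(OCc2ccccc2)c1 | intermediate
6 | 5-benzyloxy-2-(4-benzyloxy-3-bromophenyl)-7-methoxychromen-4-one | COc1cc(OCc2ccccc2)c2c(=O)cc(-c3ccc(OCc4ccccc4)c(Br)c3)oc2c1 | intermediate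
7 | 4'-benzyloxyacetophenone | CC(=O)c1ccc(OCc2ccccc2)cc1 | starting material
8 | 5-benzyloxy-2-{4-benzyloxy-3-[2-(4-benzyloxyphenyl)-2-oxoethyl]phenyl}-7-methoxychromen-4-one | COc1cc(OCc2ccccc2)c2c(=O)cc(-c3ccc(OCc4ccccc4)c(CC(=O)c4ccc(OCc5ccccc5)cc4)c3)oc2c1 | intermediate
9 | but-2-ynoic acid | CC#CC(=O)O | starting material
10 | pentafluorophenyl but-2-ynoate | CC#CC(=O)Oc1c(F)c(F)c(F)c(F)c1F | intermediate
11 | 2-Ar*-1-(4-benzyloxyphenyl)hex-4-yne-1,3-dione (drawn as the diketo tautomer; the CH centre is configurationally labile) | CC#CC(=O)C(C(=O)c1ccc(OCc2ccccc2)cc1)c1cc(-c2cc(=O)c3c(OCc4ccccc4)cc(OC)cc3o2)ccc1OCc1ccccc1 | intermediate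
12 | 3-Ar*-2-(4-benzyloxyphenyl)-6-methyl-4H-pyran-4-one | Cc1cc(=O)c(-c2cc(-c3cc(=O)c4c(OCc5ccccc5)cc(OC)cc4o3)ccc2OCc2ccccc2)c(-c2ccc(OCc3ccccc3)cc2)o1 | intermediate
13 | [3-Ar*-2-(4-benzyloxyphenyl)-4-oxo-4H-pyran-6-yl]acetic acid | OC(=O)Cc1cc(=O)c(-c2cc(-c3cc(=O)c4c(OCc5ccccc5)cc(OC)cc4o3)ccc2OCc2ccccc2)c(-c2ccc(OCc3ccccc3)cc2)o1 | intermediate
14 | potassium methyl malonate | COC(=O)CC(=O)[O-].[K+] | starting material
15 | 1-{[3-Ar*-2-(4-benzyloxyphenyl)-4-oxo-4H-pyran-6-yl]acetyl}imidazole | O=C(Cc1cc(=O)c(-c2cc(-c3cc(=O)c4c(OCc5ccccc5)cc(OC)cc4o3)ccc2OCc2ccccc2)c(-c2ccc(OCc3ccccc3)cc2)o1)n1ccnc1 | intermediate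
16 | methyl 4-[3-Ar*-2-(4-benzyloxyphenyl)-4-oxo-4H-pyran-6-yl]-3-oxobutanoate | COC(=O)CC(=O)Cc1cc(=O)c(-c2cc(-c3cc(=O)c4c(OCc5ccccc5)cc(OC)cc4o3)ccc2OCc2ccccc2)c(-c2ccc(OCc3ccccc3)cc2)o1 | intermediate
17 | 3-Ar*-2-(4-benzyloxyphenyl)-4aH-chromene-4,5,7(6H)-trione (racemic at C4a'', transient) | O=C1CC(=O)C2C(=C1)OC(c1ccc(OCc3ccccc3)cc1)=C(c1cc(-c3cc(=O)c4c(OCc5ccccc5)cc(OC)cc4o3)ccc1OCc1ccccc1)C2=O | intermediate
18 | 5-benzyloxy-2-{4-benzyloxy-3-[2-(4-benzyloxyphenyl)-5,7-dihydroxy-4-oxochromen-3-yl]phenyl}-7-methoxychromen-4-one | COc1cc(OCc2ccccc2)c2c(=O)cc(-c3ccc(OCc4ccccc4)c(-c4c(-c5ccc(OCc6ccccc6)cc5)oc5cc(O)cc(O)c5c4=O)c3)oc2c1 | intermediate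
19 | CNP0254254.0, 5-hydroxy-2-{4-hydroxy-3-[5,7-dihydroxy-2-(4-hydroxyphenyl)-4-oxochromen-3-yl]phenyl}-7-methoxychromen-4-one | COc1cc(O)c2c(=O)cc(-c3ccc(O)c(-c4c(-c5ccc(O)cc5)oc5cc(O)cc(O)c5c4=O)c3)oc2c1 | target

Total step count: 11
Longest linear sequence: 9 steps (1 → 2 → 5 → 6 → 8 → 12 → 13 → 16 → 18 → 19)

Steps most likely to fail

1. Step 10.
- **Risk:** Methoxide may open the pyranone ring before C5 reaches the ester. The released chain could then fold in the aldol sense or lactonise. The chelated, doubly deprotonated ketoester may also simply stay unreactive.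
- **Fallback:** Cross-coupling of two finished flavones replaces ring construction. It sets out from 6 and comes back to the route at 19.
- Miyaura borylation of 6 (B2pin2, Pd(dppf)Cl2, KOAc, dioxane, 90 °C) should give the 3'-pinacol boronate F1.
- Commercial apigenin would be perbenzylated (BnBr, K2CO3, DMF, 80 °C) to tri-O-benzylapigenin F2.
- Lithiation at C3 with LiN(i-Pr)2 at −78 °C and a quench with I2 should give the 3-iodoflavone F3.
- Suzuki–Miyaura coupling of the two partners (Pd(PPh3)4, K2CO3, dioxane–H2O, 90 °C) should give the penta-O-benzyl biflavone F4.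
- Hydrogenolysis under the conditions of step 11 then leads to 19.

2. Step 7.
- **Risk:** The hindered enolate may be acylated on oxygen or may add to the alkyne in the conjugate sense. The Lewis acid may strip the benzyl group from O5 next to the carbonyl. Ring closure of the chelated diketone may be slow.
- **Fallback:** A cycloaddition replaces the polar acylation. It sets out from 8 and comes back at 12.
- Silylation of 8 (Me3SiOTf, Et3N, CH2Cl2, 0 °C) should give the (Z)-trimethylsilyl enol ether F5.
- Heating with 2,2,6-trimethyl-4H-1,3-dioxin-4-one in toluene at 110 °C releases acetylketene.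
- Its hetero-Diels–Alder reaction with electron-rich enol ethers is known and should give the 2-silyloxy-2,3-dihydropyran-4-one F6.
- Catalytic TsOH then eliminates the silanol to give 12.

3. Step 8.
- **Risk:** The lateral anion may add to the flavone of a second molecule. The substrate may be poorly soluble at low temperature. The vinylogous β-keto acid may lose CO2 during work-up.
- **Fallback:** The side-chain carbon is brought in with the alkynoate, so no strong base meets the flavone. It sets out from 8 and comes back at 13.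
- Commercial 4-(tert-butyldimethylsilyloxy)but-1-yne would be lithiated (n-BuLi, THF, −78 °C) and carboxylated to 5-(tert-butyldimethylsilyloxy)pent-2-ynoic acid F7.
- This would be converted as in step 6 into its pentafluorophenyl ester F8.
- Acylation of 8 under the conditions of step 7 should pass through the acetylenic diketone F9 and give the 6-(2-silyloxyethyl)pyranone F10. Partial loss of the silyl group at this point would be harmless.
- Bu4NF in THF releases the primary alcohol F11.
- TEMPO (cat.) with PhI(OAc)2 in MeCN–H2O oxidises it to acid 13.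

Further compounds
F1 | step 10 | 5-benzyloxy-2-[4-benzyloxy-3-(4,4,5,5-tetramethyl-1,3,2-dioxaborolan-2-yl)phenyl]-7-methoxychromen-4-one | COc1cc(OCc2ccccc2)c2c(=O)cc(-c3ccc(OCc4ccccc4)c(B4OC(C)(C)C(C)(C)O4)c3)oc2c1
F2 | step 10 | 5,7-bis(benzyloxy)-2-(4-benzyloxyphenyl)chromen-4-one | O=c1cc(-c2ccc(OCc3ccccc3)cc2)oc2cc(OCc3ccccc3)cc(OCc3ccccc3)c12
F3 | step 10 | 5,7-bis(benzyloxy)-2-(4-benzyloxyphenyl)-3-iodochromen-4-one | O=c1c(I)c(-c2ccc(OCc3ccccc3)cc2)oc2cc(OCc3ccccc3)cc(OCc3ccccc3)c12
F4 | step 10 | penta-O-benzyl ether of the target | COc1cc(OCc2ccccc2)c2c(=O)cc(-c3ccc(OCc4ccccc4)c(-c4c(-c5ccc(OCc6ccccc6)cc5)oc5cc(OCc6ccccc6)cc(OCc6ccccc6)c5c4=O)c3)oc2c1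
F5 | step 7 | (Z)-trimethylsilyl enol ether of 8 | C[Si](C)(C)O/C(c1ccc(OCc2ccccc2)cc1)=C\c1cc(-c2cc(=O)c3c(OCc4ccccc4)cc(OC)cc3o2)ccc1OCc1ccccc1
F6 | step 7 | 3-Ar*-2-(4-benzyloxyphenyl)-6-methyl-2-trimethylsilyloxy-2,3-dihydropyran-4-one (racemic; both centres are lost on elimination) | CC1=CC(=O)C(c2cc(-c3cc(=O)c4c(OCc5ccccc5)cc(OC)cc4o3)ccc2OCc2ccccc2)C(O[Si](C)(C)C)(c2ccc(OCc3ccccc3)cc2)O1
F7 | step 8 | 5-(tert-butyldimethylsilyloxy)pent-2-ynoic acid | CC(C)(C)[Si](C)(C)OCCC#CC(=O)O
F8 | step 8 | pentafluorophenyl 5-(tert-butyldimethylsilyloxy)pent-2-ynoate | CC(C)(C)[Si](C)(C)OCCC#CC(=O)Oc1c(F)c(F)c(F)c(F)c1F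
F9 | step 8 | 2-Ar*-1-(4-benzyloxyphenyl)-7-(tert-butyldimethylsilyloxy)hept-4-yne-1,3-dione (diketo tautomer drawn; CH centre labile) | CC(C)(C)[Si](C)(C)OCCC#CC(=O)C(C(=O)c1ccc(OCc2ccccc2)cc1)c1cc(-c2cc(=O)c3c(OCc4ccccc4)cc(OC)cc3o2)ccc1OCc1ccccc1
F10 | step 8 | 3-Ar*-2-(4-benzyloxyphenyl)-6-[2-(tert-butyldimethylsilyloxy)ethyl]-4H-pyran-4-one | CC(C)(C)[Si](C)(C)OCCc1cc(=O)c(-c2cc(-c3cc(=O)c4c(OCc5ccccc5)cc(OC)cc4o3)ccc2OCc2ccccc2)c(-c2ccc(OCc3ccccc3)cc2)o1
F11 | step 8 | 3-Ar*-2-(4-benzyloxyphenyl)-6-(2-hydroxyethyl)-4H-pyran-4-one | OCCc1cc(=O)c(-c2cc(-c3cc(=O)c4c(OCc5ccccc5)cc(OC)cc4o3)ccc2OCc2ccccc2)c(-c2ccc(OCc3ccccc3)cc2)o1
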